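I began from late times in a closed flask, where the ratio of target to isomer of the product no longer depends on the route that made them.

| setting | dusk | winter | autumn | dawn |
|---|---|---|---|---|
| starting material | 0.016 M | 0.016 M | 0.016 M | 0.016 M (fed, over 3.20 h) |
| reagent | 0.0176 M | 0.0176 M | 0.0176 M | 0.0176 M |
| second substrate | 0.0160 M (fed, over 3.20 h) | 0.0160 M | 0.0160 M | 0.0160 M |
| time | 4.0 h |  | 4.0 h | 4.0 h |
| remark | a stirred flask in which second substrate is dosed at a steady rate over 3.20 h without added volume, worked up at 4.0 h | one stirred flow tank at steady state, fed with the mixture as stated, mean residence time 4.0 h | everything together in a closed stirred flask, run for 4.0 h | all but starting material at the start; starting material goes in evenly over 3.20 h, the run ends at 4.0 h |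

    starting material + second substrate → cross product (k1 = 0.24 /M/min)
    starting material + reagent → target (k2 = 0.79 /M/min)
    second substrate + reagent → second product (k3 = 0.85 /M/min)
    target ⇌ isomer of the product (K4 = 2.9, k4 = 0.046 /min)

1. the set-up with the highest amount of target at the outlet or at the end, in percent of the starting material put in ("none" if the first two lie within 2 percentage points) (dusk / winter / autumn / dawn / none)
2. amount of target at the outlet or at the end, in percent of the starting material put in, dusk
3. amount of target at the outlet or at the end, in percent of the starting material put in, winter
4. amount of target at the outlet or at the end, in percent of the starting material put in, autumn
5. amount of target at the outlet or at the end, in percent of the starting material put in, dawn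

- the stated concentrations are those of everything mixed, before any reaction; amounts are the same in each set-up
- the feed brings no volume worth counting
- run time (dusk): 4.0 h

Was the run long enough to count as late? Integrating the isomerisation, both ways together, gave a first-order approach to equilibrium with a relaxation half-life of 11.2 min, which is far shorter than the 4.0 h run. So in the closed flasks dusk and autumn, [target]/[isomer of the product] had to end near 1/2.9. The pool of these two then stood as target to 25.6%: this was the equilibrium share, the fraction of the pool present as target at equilibrium.

How much entered the pool? In autumn, the two substrates started level and competed for reagent with a selectivity factor of 0.929. As an estimate, I spent the whole reagent charge in the proportion of the two rate constants, which put 53.0% of the starting material in the pool. Multiplied by the share, that gave me 13.6% target for autumn.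

Did the order of addition matter? At the charges of autumn, starting material had a half-life of 0.83 h on the target path, and second substrate had 0.77 h on its own path. Both were shorter than the 3.20 h feed, so whichever substrate stood in the flask first had the earlier claim on reagent. I ranked dusk above autumn and dawn below it, and I placed winter near autumn without reckoning it.

The forecast named dusk, with 17.3% for dusk, 12% for winter, 13.5% for autumn and 8.3% for dawn, holding that “Dosing the second substrate late gives the starting material first call on the reagent”.

The simulation gave dusk as best, with 17.7% for dusk, 11.9% for winter, 13.3% for autumn and 9.02% for dawn.

The main reason dusk held no more target was the isomerisation. The dusk run without that path held 67.7% target against 17.7%, and the share applied to that figure gave 17.3%.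

A neighbour flask, dusk with 0.030 M reagent, kept 5.9% starting material and 4.11% cross product, so the share on the remaining pool gave 23.0% target. The simulation of that flask gave 23.5%.

(Its constants are invented; the flask was simulated.)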